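## The problem

The target 23 is a fully substituted phloroglucinol (ring A). C1 carries the (2R)-2-methylbutanoyl group, C2, C4 and C6 carry hydroxyl groups, and C3 and C5 are each joined through one CH2 group to C3 of a 6-ethyl-4-hydroxy-5-methyl-2-pyrone (rings B and C). Because the two pyrone arms are identical, the ring system can be assembled by one twofold bridging of an acylphloroglucinol with a one-carbon electrophile and two pyrones; the difficulty there is selectivity (bis- over mono-bridging, cross- over self-coupling), not connectivity. There is a single stereocentre, the CH(CH3)(C2H5) carbon next to the aryl ketone. No other stereocentre can control it, so it must be set by a reagent or bought, and since it is α to a carbonyl group it can be lost by enolisation under strong base or hot acid. The free enols of rings A, B and C are easily oxidised, and the CH2 bridges flanked by hydroxyl groups are cleaved or scrambled by strong acid, so harsh operations must precede the bridging. The feature that opens the route is the carbonyl carbon itself: it links ring A carbon C1 to the stereogenic CH carbon, and an aryl group and a secondary alkyl group can both be held on one boron atom and both moved from it to one carbon with retention. The stereocentre can therefore be created on boron, where it cannot enolise, by asymmetric hydroboration of a symmetric alkene.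

## Retrosynthesis

**Bridges.** The four C–C bonds of the two CH2 bridges of 23 are cut first (ring A C3–CH2 and C5–CH2, and the CH2–C3 bond of each pyrone). This gives the acylphloroglucinol 16, two equivalents of the pyrone 20 and two equivalents of the methylene donor 21. Cutting inside ring A or inside the pyrones instead would leave the bridging or the acylation to be done later under acid. The chosen cut removes two rings in one step and uses the local symmetry. The forward reaction must alkylate both free ring A carbons without pyrone self-coupling, so 20 is first converted completely into its Mannich base 22 before 16 is added.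

**Protecting groups.** Compound 16 is traced to its tris(benzyl ether) 15. Benzyl ethers are removed by neutral hydrogenolysis, whereas methyl ethers would need a boron or aluminium halide, which could enolise the ketone or strip the acyl group. The benzyl ethers must survive an aryllithium, an alkoxide base and a buffered peroxide oxidation, which they should.

**Ketone (key cut).** In 15 both bonds to the carbonyl carbon are cut, ring A C1–C(=O) and C(=O)–CH, leading to the borinic ester 12 and the one-carbon unit 13. Cutting only the aryl–acyl bond would need a preformed enantiopure acyl donor exposed to Lewis acid or strong base. Cutting only the C(=O)–CH bond would need an asymmetric α-alkylation of a hindered aryl ketone. Precursor 12 has no carbonyl group and carries the stereocentre on boron. The forward reaction must move both carbon groups from boron to the new carbon with retention, and the aryl–boron bond must survive until it does.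

**Aryl–boron bond.** Compound 12 is cut at the aryl–boron bond into the aryl bromide 9 (through the aryllithium 10 and the borate 11) and the cyclic boronate 7. A cyclic boronate takes up one carbanion cleanly, and ring-opening silylation of 11 releases the borinate without acid. The bromide is preferred to direct lithiation of 8, which would compete with benzylic deprotonation; 9 comes from 8 by one bromination.

**Stereocentre.** In 7 the C–B and C–H bonds of the sec-butyl group are cut, giving cis-but-2-ene 3 and the chiral borane 2, itself made from the terpene 1. The alkene is symmetric, so there is no regiochemical question and the reagent alone decides the configuration. The trialkylborane 4 is dealkylated to the boronate 5, which is taken through the acid 6 to 7 to separate it from the liberated terpene.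

**Pyrone.** In 20 the C4–C5 and O1–C2 bonds are cut, giving the silyl enol ether 18 and malonyl dichloride 19; 18 comes from pentan-3-one 17. The ketone is symmetric, so only one enol ether constitution is possible.

## Roads not taken

Alternative 1: The cut runs through ring A: bonds C2–C3 and C5–C6 are broken, leaving 19 as the source of C1, C2 and C6 and the symmetric ketone A2, 1,5-bis(6-ethyl-4-methoxy-5-methyl-2-oxo-2H-pyran-3-yl)pentan-3-one, whose carbonyl carbon becomes C4.
- Forward key step: after enol silylation, A2 would be C-acylated twice by 19 and the cyclohexanetrione would enolise to A1, the ring A triol with both pyronylmethyl arms in place and C1 still unsubstituted. Acylation at C1 with (2R)-2-methylbutanoyl chloride A3 and cleavage of the two pyrone methyl ethers would finish the synthesis.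
- Merits: the arms are set before ring A exists, so the mono- versus bis-bridging and self-coupling questions of step 9 never arise; here it is the better plan.
- Weak points: the same pair of reagents closes a pyrone through oxygen in step 8, so O-closure is the normal outcome and the carbocyclic C,C-closure is the exception. A2 needs a synthesis of its own. The stereocentre then arrives in a Lewis-acid acylation on a substrate that already holds the acid-labile bridges.
- Comparison: the chosen plan makes the ketone and fixes the stereocentre before any acid-sensitive feature is present, and it uses the annulation only in its natural O-closing mode.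

Alternative 2: The cut runs through both pyrones (C4–C5 and O1–C2 of each). It leads back to two equivalents of 18 and the fourfold acid chloride A5, 2,2'-[(2,4,6-trimethoxy-1,3-phenylene)bis(methylene)]di(propanedioyl dichloride).
- Forward key step: each malonyl unit of A5 would C-acylate 18 and the enol oxygen would lactonise onto the second acid chloride, giving the bis(pyrone) A4.
- Merits: this is the annulation of step 8 in its preferred mode, and substituted malonyl chlorides are good partners. The bridges are built by ordinary benzylic chemistry, which is cleaner than the bridging of step 9.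
- Weak points: A5 takes several steps and the annulation must succeed at both ends. After A4 the acyl group must still be placed on the last, most hindered ring A carbon with A3 under Lewis acid in the presence of two free pyrone enols. Three aryl methyl ethers must then be cleaved by a boron or aluminium halide next to the enolisable stereocentre and the bridges.
- Comparison: against its cleaner bridging, the chosen plan has a shorter sequence, a neutral final deprotection and no strong acid after the stereocentre exists.

Alternative 3: The cut takes the ring A C1–C(=O) bond together with the neighbouring C2–O bond. It leads to 3,5-dimethoxybenzyne A7, released from the silyl triflate A9, and (2R)-2-methylbutanoic acid A8.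
- Forward key step: CsF would release A7, the carboxylate would add through oxygen at the aryne carbon remote from the flanking methoxy group, and the aryl anion would attack the acyl carbon. The four-membered intermediate would open to the ortho-hydroxy ketone A6.
- Merits: two bonds on neighbouring carbons form in one step, as many as in the chosen key step. The regiochemistry is secured by the methoxy group beside the aryne. The stereocentre is bought, so there is no borane handling and no fragile aryl–boron bond. In robustness of the ketone-forming step, and probably in step count to a ring A ketone, it is the better plan.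
- Weak points: A8 is the less common enantiomer and its purity is set by the supplier. The insertion needs fluoride at elevated temperature, so the α-branched ketone A6 and its ester precursor meet a hot basic medium, with erosion of configuration as the risk. A9 takes several steps. Two methyl ethers remain whose cleavage needs a boron halide.
- Comparison: the chosen plan creates the stereocentre at low temperature from a symmetric alkene, gives either enantiomer by choice of terpene, keeps the centre non-enolisable until the carbonyl is formed, and ends with hydrogenolysis.

Key step: step 5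

Assumption: (−)-diisopinocampheylborane made from (+)-α-pinene is taken to add to cis-but-2-ene in the (R) sense, as in its established use with cis-alkenes; the benzyl ethers and the alkoxy group on boron are spectators chosen for this route.

## Route

Step 1
Reactants: 1 (+)-α-pinene, (1R,5R)-2,6,6-trimethylbicyclo[3.1.1]hept-2-ene
Product: 2 (−)-diisopinocampheylborane, bis[(1R,2S,3R,5R)-2,6,6-trimethylbicyclo[3.1.1]heptan-3-yl]borane
Conditions: BH3·SMe2, THF, 0 °C; kept at 0 °C for 3 d over excess 1; crystals filtered and washed cold under N2
Reagents that add atoms: borane–dimethyl sulfide, C[S+](C)[BH3-]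
Why: Twofold Brown hydroboration of the trisubstituted alkene stops at the dialkylborane; boron and hydrogen add syn from the face away from the gem-dimethyl bridge, which fixes C2 and C3 of each pinanyl group, and slow equilibration over excess 1 is known to leave the crystalline reagent richer in the homochiral form than the terpene used.

Step 2
Reactants: 3 cis-but-2-ene; 2 (−)-diisopinocampheylborane
Product: 7 2-[(2R)-butan-2-yl]-1,3,2-dioxaborinane, via sec-butyldiisopinocampheylborane 4 (not isolated), via diethyl sec-butylboronate 5 (not isolated), via sec-butylboronic acid 6 (not isolated)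
Conditions: 3 (condensed, slight excess), THF, −25 °C; CH3CHO (excess), 0 °C → rt; aq NaOH extraction, then aq HCl, Et2O; HO(CH2)3OH, pentane, rt; distillation
Reagents that add atoms: propane-1,3-diol, OCCCO
Why: Asymmetric hydroboration: syn addition of B–H to the symmetric cis-alkene, with the two pinanyl groups of 2 selecting the sense of addition, sets the (R) boron-bearing carbon by reagent control. Acetaldehyde then removes both pinanyl groups as α-pinene by β-hydride transfer without touching the sec-butyl carbon, and base extraction followed by esterification with the diol separates the boron compound from the terpene as the stable cyclic ester.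

Step 3
Reactants: 8 1,3,5-tris(benzyloxy)benzene
Product: 9 2-bromo-1,3,5-tris(benzyloxy)benzene
Conditions: NBS (1.0 equiv), CH2Cl2, −20 °C → 0 °C, dark
Reagents that add atoms: N-bromosuccinimide, O=C1CCC(=O)N1Br
Why: Electrophilic aromatic bromination of a strongly activated arene whose three free positions are equivalent; one equivalent of NBS in the cold should stop at the monobromide because the bromine adds hindrance and lowers ring reactivity.

Step 4
Reactants: 9 2-bromo-1,3,5-tris(benzyloxy)benzene; 7 2-[(2R)-butan-2-yl]-1,3,2-dioxaborinane
Product: 12 3-[(trimethylsilyl)oxy]propyl [(2R)-butan-2-yl][2,4,6-tris(benzyloxy)phenyl]borinate, via 2,4,6-tris(benzyloxy)phenyllithium 10 (not isolated), via cyclic lithium borate 11 (not isolated)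
Conditions: n-BuLi, THF, −78 °C; 7, −78 °C; Me3SiCl, −78 °C → rt; solvent exchange to pentane, filtration under Ar, used crude
Reagents that add atoms: chlorotrimethylsilane, C[Si](C)(C)Cl
Why: Bromine–lithium exchange, addition of the aryllithium to the cyclic boronic ester and ring-opening O-silylation of the resulting borate (borinic ester synthesis from a boronate) give the mixed borinate with no proton source, which matters because a 2,4,6-trialkoxyphenyl–boron bond is cleaved by acid. The sec-butyl carbon takes no part, so its configuration is kept.

Step 5
Reactants: 12 3-[(trimethylsilyl)oxy]propyl [(2R)-butan-2-yl][2,4,6-tris(benzyloxy)phenyl]borinate; 13 dichloromethyl methyl ether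
Product: 15 (2R)-2-methyl-1-[2,4,6-tris(benzyloxy)phenyl]butan-1-one, via α-methoxyalkylborane 14 (not isolated)
Conditions: 13 (1.5 equiv), THF, 0 °C; LiOCEt3 (from Et3COH and n-BuLi, hexane; 2 equiv), 0 °C → rt; then NaH2PO4/Na2HPO4 buffer (pH 8), 30% H2O2, 0 °C → rt
Reagents that add atoms: hydrogen peroxide, OO
Why: This is the DCME ketone synthesis from a borinic ester, whose closest known use is on enantiomerically enriched sec-alkyl(organyl)borinates. LiOCEt3, too hindered to bind boron, deprotonates 13 in the presence of 12 and the carbenoid LiCCl2OMe is captured at boron to give a borate. One carbon group shifts from boron to the new carbon with loss of chloride and the second follows with the remaining chlorine passing to boron, giving 14 with aryl and sec-butyl on one carbon; once the electron-rich aryl group is on carbon the remaining C–Cl bond ionises easily, which should help the second shift. Each shift is a 1,2-migration with retention at the migrating carbon, so the (R) centre from step 2 is carried over unchanged. Buffered H2O2 oxidises the C–B bond of 14 and the hemiketal loses methanol to give 15. No ring is closed and no stereocentre is created, since the carbinol carbon of 14 ends as the carbonyl carbon. The step needs both carbon groups to migrate while the alkoxy group stays, the aryl–boron bond to escape protonolysis before it migrates, and the new ketone to escape enolisation; the strictly aprotic medium, acid-free 12 and the cold pH 8 oxidation are there for this.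

Step 6
Reactants: 15 (2R)-2-methyl-1-[2,4,6-tris(benzyloxy)phenyl]butan-1-one
Product: 16 (2R)-2-methyl-1-(2,4,6-trihydroxyphenyl)butan-1-one
Conditions: H2 (1 atm), Pd/C (10 wt% Pd), EtOAc, rt
Reagents that add atoms: none
Why: Hydrogenolysis of three benzyl ethers under neutral conditions, so the α-stereocentre meets neither acid nor base; the ketone, flanked by two ortho oxygens and conjugated as a vinylogous acid, should not be reduced at 1 atm.

Step 7
Reactants: 17 pentan-3-one
Product: 18 (Z)-trimethyl(pent-2-en-3-yloxy)silane
Conditions: Me3SiOTf, Et3N, Et2O, 0 °C → rt
Reagents that add atoms: trimethylsilyl trifluoromethanesulfonate, C[Si](C)(C)OS(=O)(=O)C(F)(F)F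
Why: Amine-mediated enol silylation of a symmetric ketone, so no regiochemical question arises; the (Z) isomer is expected to predominate and either isomer leads to the same pyrone.

Step 8
Reactants: 18 (Z)-trimethyl(pent-2-en-3-yloxy)silane; 19 malonyl dichloride
Product: 20 6-ethyl-4-hydroxy-5-methyl-2H-pyran-2-one
Conditions: Et2O, −78 °C → rt, no base; crystallisation
Reagents that add atoms: none
Why: Pyrone annulation of a silyl enol ether with malonyl dichloride: C-acylation at the enol carbon with loss of Me3SiCl, then lactonisation of the enol oxygen onto the second acid chloride and tautomerisation to the 4-hydroxy-2-pyrone.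

Step 9
Reactants: 20 6-ethyl-4-hydroxy-5-methyl-2H-pyran-2-one (2.2 equiv); 21 N,N-dimethylmethaniminium iodide (Eschenmoser's salt, 2.2 equiv); 16 (2R)-2-methyl-1-(2,4,6-trihydroxyphenyl)butan-1-one
Product: 23 (2R)-1-{3,5-bis[(6-ethyl-4-hydroxy-5-methyl-2-oxo-2H-pyran-3-yl)methyl]-2,4,6-trihydroxyphenyl}-2-methylbutan-1-one (target), via pyrone Mannich base 22 (not isolated)
Conditions: 20, 21, MeCN, rt; then 16, 50 °C
Reagents that add atoms: none
Why: Mannich reaction at C3 of the pyrone, then loss of dimethylamine to the 3-methylenepyran-2,4-dione and conjugate addition (Friedel–Crafts-type C-alkylation) of the acylphloroglucinol at its two free ring carbons. Forming 22 completely before 16 is added should suppress pyrone self-coupling, and the neutral to weakly acidic medium spares the α-stereocentre.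

## Compound list

1 | (+)-α-pinene, (1R,5R)-2,6,6-trimethylbicyclo[3.1.1]hept-2-ene | CC1=CC[C@@H]2C[C@H]1C2(C)C | starting material
2 | (−)-diisopinocampheylborane, bis[(1R,2S,3R,5R)-2,6,6-trimethylbicyclo[3.1.1]heptan-3-yl]borane | [H]B([C@@H]1C[C@@H]2C[C@H]([C@H]1C)C2(C)C)[C@@H]1C[C@@H]2C[C@H]([C@H]1C)C2(C)C | intermediate
3 | cis-but-2-ene | C/C=C\C | starting material
4 | [(2R)-butan-2-yl]bis[(1R,2S,3R,5R)-2,6,6-trimethylbicyclo[3.1.1]heptan-3-yl]borane | CC[C@@H](C)B([C@@H]1C[C@@H]2C[C@H]([C@H]1C)C2(C)C)[C@@H]1C[C@@H]2C[C@H]([C@H]1C)C2(C)C | intermediate
5 | diethyl [(2R)-butan-2-yl]boronate | CC[C@@H](C)B(OCC)OCC | intermediate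
6 | [(2R)-butan-2-yl]boronic acid | CC[C@@H](C)B(O)O | intermediate
7 | 2-[(2R)-butan-2-yl]-1,3,2-dioxaborinane | CC[C@@H](C)B1OCCCO1 | intermediate
8 | 1,3,5-tris(benzyloxy)benzene | c1ccc(COc2cc(OCc3ccccc3)cc(OCc3ccccc3)c2)cc1 | starting material
9 | 2-bromo-1,3,5-tris(benzyloxy)benzene | Brc1c(OCc2ccccc2)cc(OCc2ccccc2)cc1OCc1ccccc1 | intermediate
10 | [2,4,6-tris(benzyloxy)phenyl]lithium | [Li]c1c(OCc2ccccc2)cc(OCc2ccccc2)cc1OCc1ccccc1 | intermediate
11 | lithium 2-[(2R)-butan-2-yl]-2-[2,4,6-tris(benzyloxy)phenyl]-1,3,2-dioxaborinan-2-uide | [Li+].CC[C@@H](C)[B-]1(OCCCO1)c1c(OCc2ccccc2)cc(OCc2ccccc2)cc1OCc1ccccc1 | intermediate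
12 | 3-[(trimethylsilyl)oxy]propyl [(2R)-butan-2-yl][2,4,6-tris(benzyloxy)phenyl]borinate | CC[C@@H](C)B(OCCCO[Si](C)(C)C)c1c(OCc2ccccc2)cc(OCc2ccccc2)cc1OCc1ccccc1 | intermediate
13 | dichloromethyl methyl ether | COC(Cl)Cl | starting material
14 | chloro{(2R)-1-methoxy-2-methyl-1-[2,4,6-tris(benzyloxy)phenyl]butyl}{3-[(trimethylsilyl)oxy]propoxy}borane (both epimers at C1) | CC[C@@H](C)C(OC)(B(Cl)OCCCO[Si](C)(C)C)c1c(OCc2ccccc2)cc(OCc2ccccc2)cc1OCc1ccccc1 | intermediate
15 | (2R)-2-methyl-1-[2,4,6-tris(benzyloxy)phenyl]butan-1-one | CC[C@@H](C)C(=O)c1c(OCc2ccccc2)cc(OCc2ccccc2)cc1OCc1ccccc1 | intermediate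
16 | (2R)-2-methyl-1-(2,4,6-trihydroxyphenyl)butan-1-one | CC[C@@H](C)C(=O)c1c(O)cc(O)cc1O | intermediate
17 | pentan-3-one | CCC(=O)CC | starting material
18 | (Z)-trimethyl(pent-2-en-3-yloxy)silane | C/C=C(/CC)O[Si](C)(C)C | intermediate
19 | malonyl dichloride | O=C(Cl)CC(=O)Cl | starting material
20 | 6-ethyl-4-hydroxy-5-methyl-2H-pyran-2-one | CCc1oc(=O)cc(O)c1C | intermediate
21 | N,N-dimethylmethaniminium iodide (Eschenmoser's salt) | C=[N+](C)C.[I-] | starting material
22 | 3-[(dimethylamino)methyl]-6-ethyl-4-hydroxy-5-methyl-2H-pyran-2-one (formed as its hydroiodide) | CCc1oc(=O)c(CN(C)C)c(O)c1C | intermediate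
23 | (2R)-1-{3,5-bis[(6-ethyl-4-hydroxy-5-methyl-2-oxo-2H-pyran-3-yl)methyl]-2,4,6-trihydroxyphenyl}-2-methylbutan-1-one | CCc1oc(=O)c(Cc2c(O)c(Cc3c(O)c(C)c(CC)oc3=O)c(O)c(C(=O)[C@H](C)CC)c2O)c(O)c1C | target

## Step count and risks

Total step count: 9. Longest linear sequence: 6 steps (steps 1, 2, 4, 5, 6 and 9); steps 3, 7 and 8 are side branches.

**Step 5 (key step).** What is most likely to go wrong is protonolysis of the very electron-rich aryl–boron bond before the aryl group has migrated. Also possible is slow capture of the carbenoid by a boron atom that is hindered and internally coordinated by two ortho oxygens, so that the carbenoid decays by α-elimination. After the migrations, the benzylic α-methoxy borane 14 may be protonated off instead of oxidised, and the new ketone may enolise during the oxidation.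
Fallback, from 9 back to 15: commercial (2R)-2-methylbutanoic acid F1 (the same acid as A8) would be coupled with N,O-dimethylhydroxylamine hydrochloride and a carbodiimide to (2R)-N-methoxy-N,2-dimethylbutanamide F2. Bromide 9 would be lithiated as in step 4 to 10 and added to F2 at −78 °C, and the chelated tetrahedral adduct would release 15 on aqueous work-up (Weinreb ketone synthesis). This gives up the double migration and takes the stereocentre from the chiral pool.

**Step 4.** The borate 11 may revert by loss of the stabilised, hindered aryl anion on silylation instead of opening at oxygen, and the free borinate may lose its aryl group to traces of moisture on handling.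
Fallback, from 7 back to 15, with no aryl–boron bond at any stage: Matteson homologation of 7 with LiCHCl2 (CH2Cl2, LiN(iPr)2, −78 °C) would give 2-[(2R)-1-chloro-2-methylbutyl]-1,3,2-dioxaborinane F3. Oxidation with H2O2 at pH 8 would give (2R)-2-methylbutanal F4, used at once in solution. Addition of 10, made from 9, would give (2R)-2-methyl-1-[2,4,6-tris(benzyloxy)phenyl]butan-1-ol F5, and Dess–Martin oxidation would lead to 15.

**Step 9.** The pyrone-derived methylene intermediate may be trapped by a second pyrone to give the methylenebis(pyrone), the second bridging may lag behind the first because of crowding on ring A, and O-alkylation may compete.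
Fallback, from 16 back to 23, with the roles reversed: 16 would be aminomethylated twice with 21 to (2R)-1-{3,5-bis[(dimethylamino)methyl]-2,4,6-trihydroxyphenyl}-2-methylbutan-1-one F6. Heating F6 with 20 in dioxane would expel dimethylamine and generate ring A quinone methides one after the other, each captured by C3 of the pyrone.

**Step 8.** O-acylation of the enol silane, acylation of both ends of 19 by two enol silanes, or ketene formation from 19 may divert material from the pyrone.
Fallback, from 17 back to 20: Claisen condensation of 17 with ethyl acetate (NaH) would give 3-methylhexane-2,4-dione F7. Its dianion (LiN(iPr)2, 2 equiv) would be carboxylated with CO2 at the methyl terminus to 4-methyl-3,5-dioxoheptanoic acid F8, and dehydrative lactonisation with acetic anhydride would give 20.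

## Further compounds

F1 | step 5 | (2R)-2-methylbutanoic acid | CC[C@@H](C)C(=O)O
F2 | step 5 | (2R)-N-methoxy-N,2-dimethylbutanamide | CC[C@@H](C)C(=O)N(C)OC
F3 | step 4 | 2-[(2R)-1-chloro-2-methylbutyl]-1,3,2-dioxaborinane (both epimers at C1) | CC[C@@H](C)C(Cl)B1OCCCO1
F4 | step 4 | (2R)-2-methylbutanal | CC[C@@H](C)C=O
F5 | step 4 | (2R)-2-methyl-1-[2,4,6-tris(benzyloxy)phenyl]butan-1-ol (both epimers at C1) | CC[C@@H](C)C(O)c1c(OCc2ccccc2)cc(OCc2ccccc2)cc1OCc1ccccc1
F6 | step 9 | (2R)-1-{3,5-bis[(dimethylamino)methyl]-2,4,6-trihydroxyphenyl}-2-methylbutan-1-one | CC[C@@H](C)C(=O)c1c(O)c(CN(C)C)c(O)c(CN(C)C)c1O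
F7 | step 8 | 3-methylhexane-2,4-dione (racemic, enolisable) | CCC(=O)C(C)C(C)=O
F8 | step 8 | 4-methyl-3,5-dioxoheptanoic acid (racemic, enolisable) | CCC(=O)C(C)C(=O)CC(=O)O
A1 | alternative 1 | 3,3'-[(2,4,6-trihydroxy-1,3-phenylene)bis(methylene)]bis(6-ethyl-4-methoxy-5-methyl-2H-pyran-2-one) | CCc1oc(=O)c(Cc2c(O)cc(O)c(Cc3c(OC)c(C)c(CC)oc3=O)c2O)c(OC)c1C
A2 | alternative 1 | 1,5-bis(6-ethyl-4-methoxy-5-methyl-2-oxo-2H-pyran-3-yl)pentan-3-one | CCc1oc(=O)c(CCC(=O)CCc2c(OC)c(C)c(CC)oc2=O)c(OC)c1C
A3 | alternative 1 | (2R)-2-methylbutanoyl chloride | CC[C@@H](C)C(=O)Cl
A4 | alternative 2 | 3,3'-[(2,4,6-trimethoxy-1,3-phenylene)bis(methylene)]bis(6-ethyl-4-hydroxy-5-methyl-2H-pyran-2-one) | CCc1oc(=O)c(Cc2c(OC)cc(OC)c(Cc3c(O)c(C)c(CC)oc3=O)c2OC)c(O)c1C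
A5 | alternative 2 | 2,2'-[(2,4,6-trimethoxy-1,3-phenylene)bis(methylene)]di(propanedioyl dichloride) | COc1cc(OC)c(CC(C(=O)Cl)C(=O)Cl)c(OC)c1CC(C(=O)Cl)C(=O)Cl
A6 | alternative 3 | (2R)-1-(2-hydroxy-4,6-dimethoxyphenyl)-2-methylbutan-1-one | CC[C@@H](C)C(=O)c1c(O)cc(OC)cc1OC
A7 | alternative 3 | 3,5-dimethoxybenzyne (1,2-didehydro-3,5-dimethoxybenzene) | COC1=CC(OC)=CC#C1
A8 | alternative 3 | (2R)-2-methylbutanoic acid | CC[C@@H](C)C(=O)O
A9 | alternative 3 | 3,5-dimethoxy-2-(trimethylsilyl)phenyl trifluoromethanesulfonate | COc1cc(OC)c([Si](C)(C)C)c(OS(=O)(=O)C(F)(F)F)c1
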